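**Retrosynthetic overview**

- The target is 2',4'-dihydroxy-3',6'-dimethoxy-5'-[(S)-2-methylbutanoyloxy]chalcone (chalcone numbering, C1' carries the ketone). The last disconnections are the C5' ester (from (S)-2-methylbutanoic acid, with O4' capped for the moment as a methoxymethyl ether), the two O-benzyl groups on O4' and O5', and the C1' ketone, which is carried as a silyl-protected cinnamyl carbinol.
- The strategy rests on ring A being fully substituted with the free C2' hydroxyl ortho to the carbon-bearing C1' and meta to the C6' methoxyl. This C2'(OH)–C1'(C)–C6'(OMe) resorcinol monoether motif is what a vinylketene/ynol ether benzannulation produces.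
- Key disconnection: ring A is cut at C1'–C2', C5'–C6' and C2'–C3' into a 2,3-bis(benzyloxy)-4-methoxycyclobutenone (C2' to C5' with their oxygens) and a 1-methoxyalkyne that already carries the C1' side chain (C1', C6').
- The cyclobutenone comes from squaric acid (benzyl ester, mono-reduction, O-methylation). The alkyne comes from chloroacetaldehyde dimethyl acetal and (E)-cinnamaldehyde (acetylide addition, silylation).
- Ring A is the only ring that is built; ring B arrives with cinnamaldehyde and the single stereocentre with the chiral-pool acid.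

Key step: step 6

Remark: every intermediate before the esterification is achiral or racemic. This is harmless, because the carbinol centre is oxidised to the ketone and the only stereocentre of the target is introduced with (S)-2-methylbutanoic acid.

**Route**

Step 1
Reactants: 1 squaric acid
Product: 2 dibenzyl squarate (3,4-bis(benzyloxy)cyclobut-3-ene-1,2-dione)
Conditions: BnOH (excess), PhMe, reflux, Dean–Stark
Reagents that add atoms: benzyl alcohol, OCc1ccccc1
Why: Azeotropic Fischer-type esterification of the strongly acidic vinylogous diacid with removal of water is the standard entry to dialkyl squarates.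

Step 2
Reactants: 2 dibenzyl squarate
Product: 3 rac-2,3-bis(benzyloxy)-4-hydroxycyclobut-2-en-1-one
Conditions: LiAlH(OtBu)3 (1.05 equiv), THF, −78 to −20 °C; cold aq KNaC4H4O6
Reagents that add atoms: none
Why: Chemoselective 1,2-hydride reduction of one of the two equivalent ketone carbonyls by the bulky, mild alkoxyaluminium hydride is established for squarate esters and stops after one reduction because the remaining carbonyl is a deactivated vinylogous ester; the new carbinol centre forms racemic and later becomes aromatic C3'.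

Step 3
Reactants: 3 rac-2,3-bis(benzyloxy)-4-hydroxycyclobut-2-en-1-one
Product: 4 rac-2,3-bis(benzyloxy)-4-methoxycyclobut-2-en-1-one
Conditions: MeI (excess), Ag2O, CaSO4, MeCN, rt, dark
Reagents that add atoms: iodomethane, CI
Why: Purdie O-methylation etherifies the secondary hydroxyl under essentially neutral conditions, which avoids the acid-induced collapse of 3 to a cyclobutenedione and base-induced ring opening, and the methyl ether also prevents later lactonization of the derived vinylketene to a butenolide.

Step 4
Reactants: 5 chloroacetaldehyde dimethyl acetal; 6 (E)-cinnamaldehyde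
Product: 8 rac-(E)-1-methoxy-5-phenylpent-4-en-1-yn-3-ol, via lithium methoxyacetylide 7 (not isolated)
Conditions: Et2NH, n-BuLi (3.0 equiv per 5), THF, 0 °C; add 5, 0 °C; then 6, −78 °C; H2O quench
Reagents that add atoms: none
Why: Three equivalents of LiNEt2 convert the chloroacetal by two β-eliminations (loss of MeOH, then HCl) and deprotonation into lithium methoxyacetylide, which undergoes 1,2-acetylide addition to the enal carbonyl; the carbinol centre forms racemic and is later oxidised away.

Step 5
Reactants: 8 rac-(E)-1-methoxy-5-phenylpent-4-en-1-yn-3-ol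
Product: 9 rac-(E)-tert-butyl[(1-methoxy-5-phenylpent-4-en-1-yn-3-yl)oxy]dimethylsilane
Conditions: TBSCl, imidazole, DMF, 0 °C to rt (crude 8 used directly, no acid contact)
Reagents that add atoms: tert-butyldimethylsilyl chloride, CC(C)(C)[Si](C)(C)Cl
Why: Standard silyl ether formation with a silyl chloride and imidazole keeps the acid-labile 3-hydroxy-1-alkoxyalkyne basic throughout, so that Meyer–Schuster rearrangement cannot occur, and gives an ether that withstands the thermal step.

Step 6
Reactants: 4 rac-2,3-bis(benzyloxy)-4-methoxycyclobut-2-en-1-one; 9 rac-(E)-tert-butyl[(1-methoxy-5-phenylpent-4-en-1-yn-3-yl)oxy]dimethylsilane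
Product: 14 rac-4,5-bis(benzyloxy)-2-[(E)-1-(tert-butyldimethylsilyloxy)-3-phenylprop-2-enyl]-3,6-dimethoxyphenol, via vinylketene 10 (not isolated), via vinylcyclobutenone 11 (not isolated), via dienylketene 12 (not isolated), via cyclohexadienone 13 (not isolated)
Conditions: 9 (1.5 equiv), degassed PhMe, 110 °C, sealed tube, slow addition of 4
Reagents that add atoms: none
Why: Proposed new method: heating opens cyclobutenone 4 by four-electron electrocyclic ring opening, the 4-methoxy group turning outward, to vinylketene 10, whose ketene carbon is attacked by the oxygen-free, nucleophilic carbon of ynol ether 9 in a regioselective (2+2) cycloaddition that gives vinylcyclobutenone 11 and forms the C1'–C2' and C5'–C6' bonds. A second four-electron opening (benzyloxy outward, alkenyl inward) gives dienylketene 12 with the Z geometry needed for closure, and ring A then closes by a thermal disrotatory six-electron electrocyclization that forms the C2'–C3' bond, cyclohexadienone 13 tautomerizing to phenol 14. The closest known reaction type is the Danheiser benzannulation of alkyl- or aryl-substituted cyclobutenones with alkoxy- and siloxyalkynes, and the thermal opening of 4-oxygenated 2,3-dialkoxycyclobutenones to vinylketenes is known from squarate chemistry; what is untested is the intermolecular capture of such a fully oxygenated vinylketene by an ynol ether. No new stereocentre is created, the racemic carbinol carbon being carried through unchanged. The step needs only regioselectivity, which the polarization of the ynol ether secures by placing the side-chain carbon at C1' next to the new C2' hydroxyl and the methoxy carbon at C6'; the O-methyl group of 9 has no β-hydrogen, so the alkyne cannot fragment to a ketene on heating.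

Step 7
Reactants: 14 rac-4,5-bis(benzyloxy)-2-[(E)-1-(tert-butyldimethylsilyloxy)-3-phenylprop-2-enyl]-3,6-dimethoxyphenol
Product: 15 rac-4,5-bis(benzyloxy)-2-[(E)-1-hydroxy-3-phenylprop-2-enyl]-3,6-dimethoxyphenol
Conditions: Bu4NF, THF, 0 °C; pH 7 phosphate buffer work-up; crude used at once
Reagents that add atoms: none
Why: Fluoride-mediated silyl ether cleavage, driven by Si–F bond formation, releases the carbinol under non-acidic conditions, so the doubly activated benzylic–allylic C–O bond is not ionized and the benzyl and methyl ethers are untouched.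

Step 8
Reactants: 15 rac-4,5-bis(benzyloxy)-2-[(E)-1-hydroxy-3-phenylprop-2-enyl]-3,6-dimethoxyphenol
Product: 16 4',5'-bis(benzyloxy)-2'-hydroxy-3',6'-dimethoxychalcone ((E)-1-[3,4-bis(benzyloxy)-6-hydroxy-2,5-dimethoxyphenyl]-3-phenylprop-2-en-1-one)
Conditions: activated MnO2 (excess), CH2Cl2, rt
Reagents that add atoms: none
Why: Activated MnO2 oxidation is selective for allylic and benzylic alcohols under neutral conditions and should give the 2'-hydroxychalcone, whose phenol is then held in a hydrogen bond to the ketone, with the E-alkene unchanged.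

Step 9
Reactants: 16 4',5'-bis(benzyloxy)-2'-hydroxy-3',6'-dimethoxychalcone
Product: 17 2',4',5'-trihydroxy-3',6'-dimethoxychalcone ((E)-1-(2,4,5-trihydroxy-3,6-dimethoxyphenyl)-3-phenylprop-2-en-1-one)
Conditions: BCl3 (1 M in CH2Cl2), C6HMe5 (excess), CH2Cl2, −78 °C; then H2O; handled under Ar
Reagents that add atoms: none
Why: Lewis acid-mediated O-debenzylation of aryl benzyl ethers with BCl3 and pentamethylbenzene as a non-basic benzyl cation scavenger runs at −78 °C, where the alkene is not reduced (as it would be on hydrogenolysis) and the methyl ethers should survive, the 6'-methoxyl being protected from chelation-directed cleavage because the ketone is already engaged with the boron on O2'.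

Step 10
Reactants: 17 2',4',5'-trihydroxy-3',6'-dimethoxychalcone
Product: 18 2',5'-dihydroxy-3',6'-dimethoxy-4'-(methoxymethoxy)chalcone ((E)-1-[2,5-dihydroxy-3,6-dimethoxy-4-(methoxymethoxy)phenyl]-3-phenylprop-2-en-1-one)
Conditions: MOMCl (1.05 equiv), i-Pr2NEt, degassed CH2Cl2, 0 °C, Ar
Reagents that add atoms: chloromethyl methyl ether, COCCl
Why: Regioselective Williamson-type O-alkylation is expected at O4', since that hydroxyl, para to the ketone, is the most acidic and the only one ionized by the amine base, whereas the 2'-hydroxyl is locked in the chelate and the 5'-hydroxyl is less acidic.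

Step 11
Reactants: 18 2',5'-dihydroxy-3',6'-dimethoxy-4'-(methoxymethoxy)chalcone; 19 (S)-2-methylbutanoic acid
Product: 20 2'-hydroxy-3',6'-dimethoxy-4'-(methoxymethoxy)-5'-[(S)-2-methylbutanoyloxy]chalcone ([4-hydroxy-2,5-dimethoxy-6-(methoxymethoxy)-3-[(E)-3-phenylprop-2-enoyl]phenyl] (2S)-2-methylbutanoate)
Conditions: 19 (1.2 equiv), DCC, DMAP (0.1 equiv), CH2Cl2, 0 °C to rt
Reagents that add atoms: none
Why: Steglich esterification acylates the only free, non-chelated phenol (O5'), the hydrogen-bonded 2'-hydroxyl being unreactive, and the α-stereocentre of the acid is not involved in the acyl transfer, low temperature and catalytic DMAP limiting ketene-type racemization.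

Step 12
Reactants: 20 2'-hydroxy-3',6'-dimethoxy-4'-(methoxymethoxy)-5'-[(S)-2-methylbutanoyloxy]chalcone
Product: 21 2',4'-dihydroxy-3',6'-dimethoxy-5'-[(S)-2-methylbutanoyloxy]chalcone ([2,4-dihydroxy-3,6-dimethoxy-5-[(E)-3-phenylprop-2-enoyl]phenyl] (2S)-2-methylbutanoate), the target
Conditions: CF3CO2H/CH2Cl2 (1:9), 0 °C; pH 7 buffer work-up
Reagents that add atoms: none
Why: Acid-catalysed cleavage of the aryl methoxymethyl acetal under non-nucleophilic conditions leaves the aryl ester, the enone and the α-stereocentre untouched, and the acyl group should stay on O5' because the ester of the less acidic phenol is the more stable regioisomer.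

**Compound list**

1 | squaric acid | OC1=C(O)C(=O)C1=O | starting material
2 | dibenzyl squarate (3,4-bis(benzyloxy)cyclobut-3-ene-1,2-dione) | O=C1C(=O)C(OCc2ccccc2)=C1OCc3ccccc3 | intermediate
3 | rac-2,3-bis(benzyloxy)-4-hydroxycyclobut-2-en-1-one | OC1C(OCc2ccccc2)=C(OCc3ccccc3)C1=O | intermediate
4 | rac-2,3-bis(benzyloxy)-4-methoxycyclobut-2-en-1-one | COC1C(OCc2ccccc2)=C(OCc3ccccc3)C1=O | intermediate
5 | chloroacetaldehyde dimethyl acetal (2-chloro-1,1-dimethoxyethane) | COC(CCl)OC | starting material
6 | (E)-cinnamaldehyde | O=C/C=C/c1ccccc1 | starting material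
7 | lithium methoxyacetylide (not isolated) | [Li]C#COC | intermediate
8 | rac-(E)-1-methoxy-5-phenylpent-4-en-1-yn-3-ol | COC#CC(O)/C=C/c1ccccc1 | intermediate
9 | rac-(E)-tert-butyl[(1-methoxy-5-phenylpent-4-en-1-yn-3-yl)oxy]dimethylsilane | COC#CC(O[Si](C)(C)C(C)(C)C)/C=C/c1ccccc1 | intermediate
10 | (Z)-2,3-bis(benzyloxy)-4-methoxybuta-1,3-dien-1-one (vinylketene, methoxy trans to C2; not isolated) | O=C=C(OCc1ccccc1)/C(OCc2ccccc2)=C/OC | intermediate
11 | 4-(benzyloxy)-4-[(Z)-1-(benzyloxy)-2-methoxyethenyl]-2-[(E)-1-(tert-butyldimethylsilyloxy)-3-phenylprop-2-enyl]-3-methoxycyclobut-2-en-1-one (racemic diastereomer mixture; not isolated) | O=C1C(C(O[Si](C)(C)C(C)(C)C)/C=C/c2ccccc2)=C(OC)C1(OCc3ccccc3)/C(OCc4ccccc4)=C/OC | intermediate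
12 | rac-(3Z,5Z)-4,5-bis(benzyloxy)-2-[(E)-1-(tert-butyldimethylsilyloxy)-3-phenylprop-2-enyl]-3,6-dimethoxyhexa-1,3,5-trien-1-one (dienylketene; not isolated) | O=C=C(C(O[Si](C)(C)C(C)(C)C)/C=C/c1ccccc1)/C(OC)=C(OCc2ccccc2)\C(OCc3ccccc3)=C\OC | intermediate
13 | 4,5-bis(benzyloxy)-2-[(E)-1-(tert-butyldimethylsilyloxy)-3-phenylprop-2-enyl]-3,6-dimethoxycyclohexa-2,4-dien-1-one (racemic diastereomer mixture; not isolated) | O=C1C(C(O[Si](C)(C)C(C)(C)C)/C=C/c2ccccc2)=C(OC)C(OCc3ccccc3)=C(OCc4ccccc4)C1OC | intermediate
14 | rac-4,5-bis(benzyloxy)-2-[(E)-1-(tert-butyldimethylsilyloxy)-3-phenylprop-2-enyl]-3,6-dimethoxyphenol | COc1c(OCc2ccccc2)c(OCc3ccccc3)c(OC)c(O)c1C(O[Si](C)(C)C(C)(C)C)/C=C/c4ccccc4 | intermediate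
15 | rac-4,5-bis(benzyloxy)-2-[(E)-1-hydroxy-3-phenylprop-2-enyl]-3,6-dimethoxyphenol | COc1c(OCc2ccccc2)c(OCc3ccccc3)c(OC)c(O)c1C(O)/C=C/c4ccccc4 | intermediate
16 | 4',5'-bis(benzyloxy)-2'-hydroxy-3',6'-dimethoxychalcone | COc1c(OCc2ccccc2)c(OCc3ccccc3)c(OC)c(O)c1C(=O)/C=C/c4ccccc4 | intermediate
17 | 2',4',5'-trihydroxy-3',6'-dimethoxychalcone | COc1c(O)c(O)c(OC)c(O)c1C(=O)/C=C/c2ccccc2 | intermediate
18 | 2',5'-dihydroxy-3',6'-dimethoxy-4'-(methoxymethoxy)chalcone | COc1c(O)c(OCOC)c(OC)c(O)c1C(=O)/C=C/c2ccccc2 | intermediate
19 | (S)-2-methylbutanoic acid | CC[C@H](C)C(=O)O | starting material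
20 | 2'-hydroxy-3',6'-dimethoxy-4'-(methoxymethoxy)-5'-[(S)-2-methylbutanoyloxy]chalcone | CC[C@H](C)C(=O)Oc1c(OCOC)c(OC)c(O)c(C(=O)/C=C/c2ccccc2)c1OC | intermediate
21 | 2',4'-dihydroxy-3',6'-dimethoxy-5'-[(S)-2-methylbutanoyloxy]chalcone | CC[C@H](C)C(=O)Oc1c(O)c(OC)c(O)c(C(=O)/C=C/c2ccccc2)c1OC | target

**Step count**

Total: 12 steps. Longest linear sequence: 10 steps (steps 1–3, then 6–12, from squaric acid); the alkyne branch (steps 4–5) joins at step 6.

**Steps most likely to fail**

1. Step 6 (benzannulation, proposed new method). The α-alkoxy vinylketene may dimerize or be captured by the product phenol faster than it adds to the hindered ynol ether. Alternatively, at 110 °C the silyl ether ortho to the new phenol may ionize to an o-quinone methide that closes to a 2H-chromene.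
   Fallback (known Moore rearrangement and directed metalation chemistry): it sets out from dibenzyl squarate 2 and cinnamaldehyde 6 and comes back at chalcone 16.
   - Methoxymethyl vinyl ether is α-lithiated with sec-BuLi (THF, −78 °C) and added to one carbonyl of 2 to give rac-2,3-bis(benzyloxy)-4-hydroxy-4-[1-(methoxymethoxy)ethenyl]cyclobut-2-en-1-one F1.
   - Heating F1 in p-xylene at 140 °C should trigger the four-electron opening, six-electron closure and tautomerization of a 4-alkenyl-4-hydroxycyclobutenone to give 2,3-bis(benzyloxy)-5-(methoxymethoxy)benzene-1,4-diol F2.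
   - F2 is bis-O-methylated without exposure to air (MeI, K2CO3, acetone) to 2,3-bis(benzyloxy)-1,4-dimethoxy-5-(methoxymethoxy)benzene F3.
   - The single ring hydrogen of F3, flanked by the methoxymethoxy and a methoxy group, is removed by directed ortho-lithiation (n-BuLi, THF, 0 °C), and the aryllithium is added to 6 at −78 °C to give rac-(E)-1-[3,4-bis(benzyloxy)-2,5-dimethoxy-6-(methoxymethoxy)phenyl]-3-phenylprop-2-en-1-ol F4.
   - MnO2 oxidation gives (E)-1-[3,4-bis(benzyloxy)-2,5-dimethoxy-6-(methoxymethoxy)phenyl]-3-phenylprop-2-en-1-one F5.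
   - Mild acid (HCl, MeOH/THF, 40 °C) removes the acetal ortho to the ketone and gives 16.

2. Step 7 (desilylation). During fluoride treatment, work-up or purification, the benzylic–allylic C–O bond next to the free phenol may ionize, with loss of water or silanol through an o-quinone methide and oxa-six-electron closure to a flav-3-ene.
   Fallback (the phenol is masked before the carbinol is released, so the quinone methide pathway is closed): it sets out from 14 and comes back at 16.
   - The phenol of 14 is alkylated (NaH, MOMCl, THF, 0 °C) to rac-(E)-tert-butyl[[1-[3,4-bis(benzyloxy)-2,5-dimethoxy-6-(methoxymethoxy)phenyl]-3-phenylprop-2-en-1-yl]oxy]dimethylsilane F6.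
   - Bu4NF then gives rac-(E)-1-[3,4-bis(benzyloxy)-2,5-dimethoxy-6-(methoxymethoxy)phenyl]-3-phenylprop-2-en-1-ol F4.
   - MnO2 oxidation gives (E)-1-[3,4-bis(benzyloxy)-2,5-dimethoxy-6-(methoxymethoxy)phenyl]-3-phenylprop-2-en-1-one F5.
   - HCl in MeOH/THF removes the acetal to give 16.

3. Step 10 (regioselective capping of O4'). Alkylation may occur at O5' or at both catechol oxygens, and the electron-rich triol may be oxidised by air to a quinone under basic conditions.
   Fallback (the two oxygens are told apart by the reactivity of their esters, not by their acidity toward alkylation): it sets out from 17 (with acid 19), comes back at the target 21 and bypasses steps 10–12.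
   - Both catechol hydroxyls of 17 are acylated with 19 (2.5 equiv, DCC, catalytic DMAP, CH2Cl2, 0 °C) to give [2-hydroxy-3,6-dimethoxy-5-[(2S)-2-methylbutanoyl]oxy-4-[(E)-3-phenylprop-2-enoyl]... in chalcone terms 2'-hydroxy-3',6'-dimethoxy-4',5'-bis[(S)-2-methylbutanoyloxy]chalcone F7.
   - The 4'-ester, whose phenoxide leaving group is para to the ketone, is the more electrophilic of the two and should be removed selectively by mild methanolysis (NH4OAc, MeOH, rt), as is known for aryl esters para to a carbonyl in polyacylated flavonoids, to leave 21.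

**Further compounds**

F1 | step 6 | rac-2,3-bis(benzyloxy)-4-hydroxy-4-[1-(methoxymethoxy)ethenyl]cyclobut-2-en-1-one | C=C(OCOC)C1(O)C(OCc2ccccc2)=C(OCc3ccccc3)C1=O
F2 | step 6 | 2,3-bis(benzyloxy)-5-(methoxymethoxy)benzene-1,4-diol | COCOc1cc(O)c(OCc2ccccc2)c(OCc3ccccc3)c1O
F3 | step 6 | 2,3-bis(benzyloxy)-1,4-dimethoxy-5-(methoxymethoxy)benzene | COCOc1cc(OC)c(OCc2ccccc2)c(OCc3ccccc3)c1OC
F4 | step 6 | rac-(E)-1-[3,4-bis(benzyloxy)-2,5-dimethoxy-6-(methoxymethoxy)phenyl]-3-phenylprop-2-en-1-ol | COCOc1c(C(O)/C=C/c2ccccc2)c(OC)c(OCc3ccccc3)c(OCc4ccccc4)c1OC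
F5 | step 6 | (E)-1-[3,4-bis(benzyloxy)-2,5-dimethoxy-6-(methoxymethoxy)phenyl]-3-phenylprop-2-en-1-one | COCOc1c(C(=O)/C=C/c2ccccc2)c(OC)c(OCc3ccccc3)c(OCc4ccccc4)c1OC
F6 | step 7 | rac-(E)-tert-butyl[[1-[3,4-bis(benzyloxy)-2,5-dimethoxy-6-(methoxymethoxy)phenyl]-3-phenylprop-2-en-1-yl]oxy]dimethylsilane | COCOc1c(C(O[Si](C)(C)C(C)(C)C)/C=C/c2ccccc2)c(OC)c(OCc3ccccc3)c(OCc4ccccc4)c1OC
F7 | step 10 | 2'-hydroxy-3',6'-dimethoxy-4',5'-bis[(S)-2-methylbutanoyloxy]chalcone | CC[C@H](C)C(=O)Oc1c(OC(=O)[C@@H](C)CC)c(OC)c(O)c(C(=O)/C=C/c2ccccc2)c1OC
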